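The route rests on disconnecting both aryl groups from the five-membered ring (ring B) of the indane, that is, the C2–aryl and C3–aryl bonds. Because the 4-hydroxyphenyl group on C2 and the 3,5-dihydroxyphenyl group on C3 are cis, both can be delivered in one syn three-component diarylation of a C2=C3 indene, which sets both stereocentres under ligand control. The alkene partner is a racemic 4,6-bis(benzyloxy)-1H-indene whose C1 is a quaternary β-keto benzyl ester carrying the aroyl group; this blocks tautomerisation and β-hydride elimination. Global hydrogenolysis then triggers decarboxylation, and kinetic protonation of the enol sets C1 cis to both aryl groups.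

Key step: step 7

Assumption: the sense of induction of the chiral bisphosphine cannot be predicted for this untested alkene; the enantiomer of BINAP that delivers (2S,3R)-14 would be fixed in a trial run, and the route is written for it.

Remark: C1 is made quaternary on an open-chain β-keto ester before ring B is closed, so no ambident indenyl anion has to be acylated and no O- versus C-acylation has to be controlled.

Step 1
Reactants: 1 (3,5-dihydroxyphenyl)acetic acid
Product: 2 benzyl [3,5-bis(benzyloxy)phenyl]acetate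
Conditions: BnBr (3.3 equiv), K2CO3, DMF, 60 °C
Reagents that add atoms: benzyl bromide, BrCc1ccccc1
Why: Carbonate-mediated SN2 benzylation (Williamson ether synthesis together with carboxylate alkylation) should cap both phenols and the acid in one operation.

Step 2
Reactants: 2 benzyl [3,5-bis(benzyloxy)phenyl]acetate; 3 4-(benzyloxy)benzoyl chloride
Product: 4 benzyl 2-[3,5-bis(benzyloxy)phenyl]-3-[4-(benzyloxy)phenyl]-3-oxopropanoate (racemic)
Conditions: LiN(SiMe3)2 (2.1 equiv), THF, −78 °C; then 3 (1.0 equiv), −78 → 0 °C; aq NH4Cl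
Reagents that add atoms: none
Why: Crossed Claisen-type C-acylation of the lithium ester enolate by the aroyl chloride should give the β-keto ester, the second equivalent of base storing the more acidic product as its enolate, and the new α-stereocentre is racemic and of no consequence.

Step 3
Reactants: 4 benzyl 2-[3,5-bis(benzyloxy)phenyl]-3-[4-(benzyloxy)phenyl]-3-oxopropanoate; 5 tert-butyl bromoacetate
Product: 6 1-benzyl 4-tert-butyl 2-[4-(benzyloxy)benzoyl]-2-[3,5-bis(benzyloxy)phenyl]butanedioate (racemic)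
Conditions: K2CO3, acetone, 50 °C
Reagents that add atoms: none
Why: SN2 C-alkylation of the stabilised β-keto ester enolate by the reactive α-bromo ester should create the quaternary carbon (later C1) as a racemate and attach the two carbons that become C2 and C3.

Step 4
Reactants: 6 1-benzyl 4-tert-butyl 2-[4-(benzyloxy)benzoyl]-2-[3,5-bis(benzyloxy)phenyl]butanedioate
Product: 9 benzyl 4,6-bis(benzyloxy)-1-[4-(benzyloxy)benzoyl]-3-oxo-2,3-dihydro-1H-indene-1-carboxylate (racemic), via succinic half-acid 7 (not isolated), via mixed trifluoroacetic anhydride 8 (not isolated)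
Conditions: CF3CO2H/CH2Cl2 (1:4), 0 °C → rt; then (CF3CO)2O (2 equiv), 0 °C → rt
Reagents that add atoms: none
Why: Acidolysis of the tert-butyl ester followed by intramolecular Friedel–Crafts acylation through the mixed anhydride should close ring B at an aryl position ortho to one benzyloxy group and para to the other, the two ortho positions being equivalent.

Step 5
Reactants: 9 benzyl 4,6-bis(benzyloxy)-1-[4-(benzyloxy)benzoyl]-3-oxo-2,3-dihydro-1H-indene-1-carboxylate
Product: 10 benzyl 4,6-bis(benzyloxy)-1-[4-(benzyloxy)benzoyl]-3-{[(trifluoromethyl)sulfonyl]oxy}-1H-indene-1-carboxylate (racemic)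
Conditions: KN(SiMe3)2, THF, −78 °C; then 2-[N,N-bis(trifluoromethylsulfonyl)amino]-5-chloropyridine, −78 → −40 °C; aq NH4Cl
Reagents that add atoms: 2-[N,N-bis(trifluoromethylsulfonyl)amino]-5-chloropyridine, Clc1ccc(N(S(=O)(=O)C(F)(F)F)S(=O)(=O)C(F)(F)F)nc1
Why: C2 carries the only enolisable hydrogens of the molecule, so enol triflate formation through the potassium enolate should occur at C2–C3 alone, and the low temperature keeps the enolate short-lived.

Step 6
Reactants: 10 benzyl 4,6-bis(benzyloxy)-1-[4-(benzyloxy)benzoyl]-3-{[(trifluoromethyl)sulfonyl]oxy}-1H-indene-1-carboxylate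
Product: 11 benzyl 4,6-bis(benzyloxy)-1-[4-(benzyloxy)benzoyl]-1H-indene-1-carboxylate (racemic)
Conditions: Pd(OAc)2 (5 mol%), PPh3 (10 mol%), HCO2H, Et3N, DMF, 60 °C
Reagents that add atoms: none
Why: Palladium-catalysed formate reduction of the enol triflate (oxidative addition, formate exchange, loss of CO2, C–H reductive elimination) should replace the triflate by hydrogen and leave the C2=C3 bond in place, since the quaternary C1 prevents its migration.

Step 7
Reactants: 11 benzyl 4,6-bis(benzyloxy)-1-[4-(benzyloxy)benzoyl]-1H-indene-1-carboxylate (racemic); 12 1-(benzyloxy)-4-iodobenzene; 13 [3,5-bis(benzyloxy)phenyl]boronic acid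
Product: 14 benzyl (2S,3R)-4,6-bis(benzyloxy)-1-[4-(benzyloxy)benzoyl]-2-[4-(benzyloxy)phenyl]-3-[3,5-bis(benzyloxy)phenyl]-2,3-dihydro-1H-indene-1-carboxylate, 2,3-cis, both C1 epimers
Conditions: Pd2(dba)3 (5 mol%), BINAP (12 mol%, enantiomer as required for the 2S,3R product), Ag2CO3 (1.5 equiv), 12 (2 equiv), 13 (2.5 equiv by syringe pump), dioxane, 50 °C
Reagents that add atoms: none
Why: Proposed new method: zerovalent palladium carrying the chiral bisphosphine should insert into the C–I bond of 12, silver should remove iodide, and the cationic arylpalladium should add syn across C2=C3 of 11 with the aryl group on C2 and divalent palladium on benzylic C3, after which 13 transmetallates and C3–aryl reductive elimination with retention leaves the two aryl groups cis. Nearest precedent is the cis-exo aryl halide/arylboronic acid diarylation of norbornene under palladium catalysis, together with metal-catalysed 1,2-diarylation of styrenes and syn-arylboration of indene. No ring is closed. The C2 stereocentre is set by the ligand-controlled choice of alkene face in the migratory insertion, and the C3 stereocentre follows from it because insertion is syn and reductive elimination is stereoretentive. β-Hydride elimination is shut off because C1 is quaternary and the single hydrogen on C2 lies anti to palladium, and the regiochemistry is secured by η3-benzyl stabilisation at C3 next to the ortho/para-dialkoxy benzo ring. The step needs the ligand to override the small facial bias of the two C1 carbonyl groups for both enantiomers of 11 and needs insertion to outpace direct biaryl coupling, which the strained styrene-type alkene, slow addition of 13 and the hydroxide-free silver conditions (which also spare the cleavable β-keto ester) are meant to secure.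

Step 8
Reactants: 14 benzyl (2S,3R)-4,6-bis(benzyloxy)-1-[4-(benzyloxy)benzoyl]-2-[4-(benzyloxy)phenyl]-3-[3,5-bis(benzyloxy)phenyl]-2,3-dihydro-1H-indene-1-carboxylate (both C1 epimers)
Product: 17 target (1R,2R,3R all-cis ketone), via β-keto acid 15 (not isolated), via exocyclic enol 16 (not isolated)
Conditions: H2 (1 atm), 10% Pd/C, EtOAc/MeOH, rt
Reagents that add atoms: none
Why: Hydrogenolysis of the seven benzyl–oxygen bonds should free six phenols and the β-keto acid, which should lose CO2 through a cyclic transition state to the exocyclic enol, and kinetic protonation of that enol at C1 on the face opposite the C2 aryl group should place the aroyl group cis to both aryl groups (1R).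

Compound list
1 | (3,5-dihydroxyphenyl)acetic acid | OC(=O)Cc1cc(O)cc(O)c1 | starting material
2 | benzyl [3,5-bis(benzyloxy)phenyl]acetate | O=C(Cc1cc(OCc2ccccc2)cc(OCc2ccccc2)c1)OCc1ccccc1 | intermediate
3 | 4-(benzyloxy)benzoyl chloride | O=C(Cl)c1ccc(OCc2ccccc2)cc1 | starting material
4 | benzyl 2-[3,5-bis(benzyloxy)phenyl]-3-[4-(benzyloxy)phenyl]-3-oxopropanoate (racemic) | O=C(OCc1ccccc1)C(C(=O)c1ccc(OCc2ccccc2)cc1)c1cc(OCc2ccccc2)cc(OCc2ccccc2)c1 | intermediate
5 | tert-butyl bromoacetate | CC(C)(C)OC(=O)CBr | starting material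
6 | 1-benzyl 4-tert-butyl 2-[4-(benzyloxy)benzoyl]-2-[3,5-bis(benzyloxy)phenyl]butanedioate (racemic) | O=C(OCc1ccccc1)C(CC(=O)OC(C)(C)C)(C(=O)c1ccc(OCc2ccccc2)cc1)c1cc(OCc2ccccc2)cc(OCc2ccccc2)c1 | intermediate
7 | 3-[(benzyloxy)carbonyl]-3-[3,5-bis(benzyloxy)phenyl]-4-[4-(benzyloxy)phenyl]-4-oxobutanoic acid (racemic) | O=C(OCc1ccccc1)C(CC(=O)O)(C(=O)c1ccc(OCc2ccccc2)cc1)c1cc(OCc2ccccc2)cc(OCc2ccccc2)c1 | intermediate (not isolated)
8 | mixed trifluoroacetic anhydride of acid 7 (racemic) | O=C(OCc1ccccc1)C(CC(=O)OC(=O)C(F)(F)F)(C(=O)c1ccc(OCc2ccccc2)cc1)c1cc(OCc2ccccc2)cc(OCc2ccccc2)c1 | intermediate (not isolated)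
9 | benzyl 4,6-bis(benzyloxy)-1-[4-(benzyloxy)benzoyl]-3-oxo-2,3-dihydro-1H-indene-1-carboxylate (racemic) | O=C(OCc1ccccc1)C1(C(=O)c2ccc(OCc3ccccc3)cc2)CC(=O)c2c(OCc3ccccc3)cc(OCc3ccccc3)cc21 | intermediate
10 | benzyl 4,6-bis(benzyloxy)-1-[4-(benzyloxy)benzoyl]-3-{[(trifluoromethyl)sulfonyl]oxy}-1H-indene-1-carboxylate (racemic) | O=C(OCc1ccccc1)C1(C(=O)c2ccc(OCc3ccccc3)cc2)C=C(OS(=O)(=O)C(F)(F)F)c2c(OCc3ccccc3)cc(OCc3ccccc3)cc21 | intermediate
11 | benzyl 4,6-bis(benzyloxy)-1-[4-(benzyloxy)benzoyl]-1H-indene-1-carboxylate (racemic) | O=C(OCc1ccccc1)C1(C(=O)c2ccc(OCc3ccccc3)cc2)C=Cc2c(OCc3ccccc3)cc(OCc3ccccc3)cc21 | intermediate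
12 | 1-(benzyloxy)-4-iodobenzene | Ic1ccc(OCc2ccccc2)cc1 | starting material
13 | [3,5-bis(benzyloxy)phenyl]boronic acid | OB(O)c1cc(OCc2ccccc2)cc(OCc2ccccc2)c1 | starting material
14 | benzyl (2S,3R)-4,6-bis(benzyloxy)-1-[4-(benzyloxy)benzoyl]-2-[4-(benzyloxy)phenyl]-3-[3,5-bis(benzyloxy)phenyl]-2,3-dihydro-1H-indene-1-carboxylate, both C1 epimers | O=C(OCc1ccccc1)C1(C(=O)c2ccc(OCc3ccccc3)cc2)c2cc(OCc3ccccc3)cc(OCc3ccccc3)c2[C@@H](c2cc(OCc3ccccc3)cc(OCc3ccccc3)c2)[C@H]1c1ccc(OCc2ccccc2)cc1 | intermediate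
15 | (2S,3R)-3-(3,5-dihydroxyphenyl)-4,6-dihydroxy-1-(4-hydroxybenzoyl)-2-(4-hydroxyphenyl)-2,3-dihydro-1H-indene-1-carboxylic acid, both C1 epimers | O=C(O)C1(C(=O)c2ccc(O)cc2)c2cc(O)cc(O)c2[C@@H](c2cc(O)cc(O)c2)[C@H]1c1ccc(O)cc1 | intermediate (not isolated)
16 | 4-{[(2S,3R)-3-(3,5-dihydroxyphenyl)-4,6-dihydroxy-2-(4-hydroxyphenyl)-2,3-dihydro-1H-inden-1-ylidene](hydroxy)methyl}phenol (enol, double-bond geometry not defined) | OC(c1ccc(O)cc1)=C1c2cc(O)cc(O)c2[C@@H](c2cc(O)cc(O)c2)[C@H]1c1ccc(O)cc1 | intermediate (not isolated)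
17 | [(1R,2R,3R)-3-(3,5-dihydroxyphenyl)-4,6-dihydroxy-2-(4-hydroxyphenyl)-2,3-dihydro-1H-inden-1-yl](4-hydroxyphenyl)methanone | O=C(c1ccc(O)cc1)[C@H]1c2cc(O)cc(O)c2[C@@H](c2cc(O)cc(O)c2)[C@H]1c1ccc(O)cc1 | target

Total step count: 8. Longest linear sequence: 8 steps (1 → 17).

Steps most likely to fail

Step 7. Direct biaryl coupling may outrun alkene insertion next to the quaternary carbon. The catalyst may also fail to override the facial bias of C1 for one enantiomer of 11, which would erode the optical purity or leave half of the material unreacted. The fallback replaces the diarylation by a syn hydrogenation and uses known reaction types only. It sets out from indanone 9. Palladium-catalysed ketone α-arylation with 12 (Pd(OAc)2, XPhos, K3PO4, toluene, 80 °C) should give benzyl 4,6-bis(benzyloxy)-1-[4-(benzyloxy)benzoyl]-2-[4-(benzyloxy)phenyl]-3-oxo-2,3-dihydro-1H-indene-1-carboxylate F1. Enol triflate formation as in step 5 should give the 2-aryl-3-triflyloxy-1H-indene F2. Suzuki–Miyaura coupling with 13 (Pd(PPh3)4, anhydrous K3PO4, dioxane, 80 °C) should give the 2,3-diaryl-1H-indene F3. Asymmetric hydrogenation of its tetrasubstituted C2=C3 bond (H2, 50 bar, CH2Cl2, [Ir(cod)(L)]B[C6H3(CF3)2]4 with L = (S)-4-tert-butyl-2-[2-(diphenylphosphanyl)phenyl]-4,5-dihydro-1,3-oxazole or its antipode) should deliver both hydrogens to one face and so the cis-diaryl compound. The fallback rejoins the route at 14.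

Step 8. Enol–ketone equilibration during or after decarboxylation may erode the kinetic C1 configuration toward the more stable 1,2-trans epimer, and the aryl ketone may be partly reduced on prolonged exposure. The fallback separates ester removal from the setting of C1 and sets out from 14. Krapcho dealkoxycarbonylation (LiCl, wet DMSO, 130 °C) should remove the ester alone and give [(2R,3R)-4,6-bis(benzyloxy)-2-[4-(benzyloxy)phenyl]-3-[3,5-bis(benzyloxy)phenyl]-2,3-dihydro-1H-inden-1-yl][4-(benzyloxy)phenyl]methanone as a C1 epimer mixture F4. Its potassium enolate (KN(SiMe3)2, THF, −78 °C) should be protonated at −78 °C by acetic acid on the face away from the C2 aryl group to give the (1R,2R,3R) all-cis hexabenzyl ketone F5. Brief neutral hydrogenolysis (H2, 10% Pd/C, EtOAc, rt) should then return the route at 17.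

Step 4. Acid may remove or shift benzyl groups on the electron-rich rings, and intermolecular trifluoroacetylation may compete with ring closure. The fallback closes ring B by hydroxyalkylation instead of acylation and sets out from β-keto ester 4. C-Allylation (allyl bromide, K2CO3, acetone, 50 °C) should give benzyl 2-[4-(benzyloxy)benzoyl]-2-[3,5-bis(benzyloxy)phenyl]pent-4-enoate F6. Lemieux–Johnson cleavage (OsO4 cat., NaIO4, 2,6-lutidine, dioxane/H2O) should give benzyl 2-[4-(benzyloxy)benzoyl]-2-[3,5-bis(benzyloxy)phenyl]-4-oxobutanoate F7. Catalytic TsOH in toluene at 60 °C should effect intramolecular Friedel–Crafts hydroxyalkylation to benzyl 4,6-bis(benzyloxy)-1-[4-(benzyloxy)benzoyl]-3-hydroxy-2,3-dihydro-1H-indene-1-carboxylate F8, which should dehydrate in the same flask. The fallback rejoins the route at 11 and bypasses steps 5 and 6.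

Further compounds
F1 | step 7 | benzyl 4,6-bis(benzyloxy)-1-[4-(benzyloxy)benzoyl]-2-[4-(benzyloxy)phenyl]-3-oxo-2,3-dihydro-1H-indene-1-carboxylate (diastereomer mixture) | O=C(OCc1ccccc1)C1(C(=O)c2ccc(OCc3ccccc3)cc2)C(c2ccc(OCc3ccccc3)cc2)C(=O)c2c(OCc3ccccc3)cc(OCc3ccccc3)cc21
F2 | step 7 | benzyl 4,6-bis(benzyloxy)-1-[4-(benzyloxy)benzoyl]-2-[4-(benzyloxy)phenyl]-3-{[(trifluoromethyl)sulfonyl]oxy}-1H-indene-1-carboxylate (racemic) | O=C(OCc1ccccc1)C1(C(=O)c2ccc(OCc3ccccc3)cc2)C(c2ccc(OCc3ccccc3)cc2)=C(OS(=O)(=O)C(F)(F)F)c2c(OCc3ccccc3)cc(OCc3ccccc3)cc21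
F3 | step 7 | benzyl 4,6-bis(benzyloxy)-1-[4-(benzyloxy)benzoyl]-2-[4-(benzyloxy)phenyl]-3-[3,5-bis(benzyloxy)phenyl]-1H-indene-1-carboxylate (racemic) | O=C(OCc1ccccc1)C1(C(=O)c2ccc(OCc3ccccc3)cc2)C(c2ccc(OCc3ccccc3)cc2)=C(c2cc(OCc3ccccc3)cc(OCc3ccccc3)c2)c2c(OCc3ccccc3)cc(OCc3ccccc3)cc21
F4 | step 8 | [(2R,3R)-4,6-bis(benzyloxy)-2-[4-(benzyloxy)phenyl]-3-[3,5-bis(benzyloxy)phenyl]-2,3-dihydro-1H-inden-1-yl][4-(benzyloxy)phenyl]methanone, C1 epimer mixture | O=C(c1ccc(OCc2ccccc2)cc1)C1c2cc(OCc3ccccc3)cc(OCc3ccccc3)c2[C@@H](c2cc(OCc3ccccc3)cc(OCc3ccccc3)c2)[C@H]1c1ccc(OCc2ccccc2)cc1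
F5 | step 8 | [(1R,2R,3R)-4,6-bis(benzyloxy)-2-[4-(benzyloxy)phenyl]-3-[3,5-bis(benzyloxy)phenyl]-2,3-dihydro-1H-inden-1-yl][4-(benzyloxy)phenyl]methanone | O=C(c1ccc(OCc2ccccc2)cc1)[C@H]1c2cc(OCc3ccccc3)cc(OCc3ccccc3)c2[C@@H](c2cc(OCc3ccccc3)cc(OCc3ccccc3)c2)[C@H]1c1ccc(OCc2ccccc2)cc1
F6 | step 4 | benzyl 2-[4-(benzyloxy)benzoyl]-2-[3,5-bis(benzyloxy)phenyl]pent-4-enoate (racemic) | C=CCC(C(=O)OCc1ccccc1)(C(=O)c1ccc(OCc2ccccc2)cc1)c1cc(OCc2ccccc2)cc(OCc2ccccc2)c1
F7 | step 4 | benzyl 2-[4-(benzyloxy)benzoyl]-2-[3,5-bis(benzyloxy)phenyl]-4-oxobutanoate (racemic) | O=CCC(C(=O)OCc1ccccc1)(C(=O)c1ccc(OCc2ccccc2)cc1)c1cc(OCc2ccccc2)cc(OCc2ccccc2)c1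
F8 | step 4 | benzyl 4,6-bis(benzyloxy)-1-[4-(benzyloxy)benzoyl]-3-hydroxy-2,3-dihydro-1H-indene-1-carboxylate (diastereomer mixture) | O=C(OCc1ccccc1)C1(C(=O)c2ccc(OCc3ccccc3)cc2)CC(O)c2c(OCc3ccccc3)cc(OCc3ccccc3)cc21
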